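**Plan**
1. The retrosynthesis cuts two bonds: first the acyl C1–O bond to the OCH2CH2Ar oxygen, then the C8–C9 CH2–CH2 bond in the middle of the pentacosanoyl chain.
2. The hardest feature is the odd, unbranched C25 chain, which the even-numbered natural fat pool does not hold. The C8–C9 cut solves the parity as 17 + 8: stearic acid 1 (C18 minus CO2) plus monomethyl azelate 2 (C9 minus CO2), both bulk acids.
3. Enabling feature: C2–C25 of the acyl part is a bare polymethylene run with no branch, heteroatom or π-bond. C8 and C9 are therefore plain primary carbons of like polarity, and they can be joined as the primary radicals 3 and 4 on a platinum anode (mixed Kolbe electrolysis), seven CH2 groups away from the inert ester carbon C1.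
4. Forward: step 1 joins the chain to methyl pentacosanoate 5. Step 2 passes the acyl group to the aliphatic OH of tyrosol 6 through a lipase acyl-enzyme, as an acyltransferase would, and gives 7. The easily oxidised 4-hydroxyphenyl ring never meets the anode, and no protecting group is used.
5. No ring is formed and no stereochemistry has to be set.

Key step: step 1

Remark on the chemistry: the target has no stereocentre and no stereogenic double bond. It is achiral, so the SMILES defines it completely and "single enantiomer" calls for no stereocontrol.

**Step 1**
Reactants: 1 stearic acid (octadecanoic acid, homologue-free grade); 2 monomethyl azelate (9-methoxy-9-oxononanoic acid)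
Product: 5 methyl pentacosanoate, via heptadecyl radical 3 (not isolated), via 8-methoxy-8-oxooctyl radical 4 (not isolated)
Conditions: Pt anode, Pt cathode, undivided cell, constant current ca. 0.2 A cm⁻², 1 (1 equiv), 2 (3 equiv), NaOMe (5 mol % of total CO2H), MeOH, 45–50 °C, polarity reversed at intervals, run to pH ca. 8
Reagents that add atoms: none
Why: Mixed Kolbe electrolysis: both carboxylates are discharged on platinum at high current density, where the adsorbed carboxylate layer shields the solvent, lose CO2 and give the primary radicals 3 and 4 in high local concentration at the electrode, where they combine to the new C8–C9 σ-bond, a union of two carbons of like polarity. The closest known reaction type is the anodic cross-coupling of a saturated or monounsaturated C18 fatty acid with the methyl half-ester of an α,ω-diacid, the classical electrochemical way of lengthening fatty acid chains. No ring is closed and no stereocentre is formed. The step needs the radical path and not the cationic Hofer–Moest path, which the substrates secure because both radical carbons are unbranched primary CH2 groups without an α-donor and are hard to oxidise further, helped by smooth Pt, weakly acidic MeOH and high current density. Cross- against homo-coupling is only statistical, so the cheap half-ester 2 is used in excess to draw radical 3 into the cross product, and the three coupling products carry zero, one and two ester groups and should part cleanly on silica or by crystallisation. The methyl ester at C1 is not electroactive, sits seven carbons from the radical centre, and its exchange with the solvent MeOH is degenerate.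

**Step 2**
Reactants: 5 methyl pentacosanoate; 6 tyrosol (4-(2-hydroxyethyl)phenol)
Product: 7 2-(4-hydroxyphenyl)ethyl pentacosanoate (target)
Conditions: immobilised Candida antarctica lipase B (on acrylic resin), 6 (2 equiv), 2-methyl-2-butanol, 5 Å MS, 60 °C; excess 6 removed by aqueous wash
Reagents that add atoms: none
Why: Lipase-catalysed transesterification through a serine acyl-enzyme, a reaction type well known for tyrosol and long-chain fatty esters, should pass the unbranched acyl chain of 5 only to the primary aliphatic OH of 6, because the phenolic OH is a poor nucleophile towards the acyl-enzyme and any aryl ester would itself be an activated acyl donor that the enzyme cleaves again, while uptake of MeOH by the sieves drives the equilibrium and no stereocentre is involved.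

**Compound list**
1 | stearic acid (octadecanoic acid) | CCCCCCCCCCCCCCCCCC(=O)O | starting material
2 | monomethyl azelate (9-methoxy-9-oxononanoic acid) | COC(=O)CCCCCCCC(=O)O | starting material
3 | heptadecyl radical | CCCCCCCCCCCCCCCC[CH2] | intermediate
4 | 8-methoxy-8-oxooctyl radical | [CH2]CCCCCCC(=O)OC | intermediate
5 | methyl pentacosanoate | CCCCCCCCCCCCCCCCCCCCCCCCC(=O)OC | intermediate
6 | tyrosol (4-(2-hydroxyethyl)phenol) | OCCc1ccc(O)cc1 | starting material
7 | 2-(4-hydroxyphenyl)ethyl pentacosanoate | CCCCCCCCCCCCCCCCCCCCCCCCC(=O)OCCc1ccc(O)cc1 | target

**Total step count:** 2
**Longest linear sequence:** 2

**Steps most likely to fail** (the route has only two steps, so both are ranked)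

1. Step 1 (key step).
   - What may go wrong: partner selection at the anode is purely statistical, and radicals are lost by disproportionation. Waxy products that dissolve poorly in MeOH may passivate the anode, so that the current efficiency collapses. Chain homologues from an impure grade of 1 would be carried through as species that cannot be separated later.
   - Fallback: it sets out from 6 and comes back at 7, replacing both steps by an olefin-based chain assembly. Compound 6 is acylated at the aliphatic OH with commercial undec-10-enoic acid (immobilised Candida antarctica lipase B, 2-methyl-2-butanol, 4 Å MS, 55 °C) to give 2-(4-hydroxyphenyl)ethyl undec-10-enoate F1.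
   - Cross-metathesis of F1 with an excess of commercial 1-hexadecene follows (second-generation Ru–NHC alkylidene catalyst, 1,4-benzoquinone additive against double-bond migration, CH2Cl2, 40 °C). It should give 2-(4-hydroxyphenyl)ethyl pentacos-10-enoate F2 as an E/Z mixture of no consequence (11 + 16 − 2 = 25 carbons).
   - Hydrogenation (H2, Pd/C, EtOAc, rt) saturates C10=C11 without touching the phenol or the ester and gives 7.

2. Step 2.
   - What may go wrong: the very long, waxy methyl ester may acylate the enzyme slowly, the released methanol may inhibit the lipase, and the reaction may stall at the transesterification equilibrium.
   - Fallback: it sets out from 5 and comes back at 7. It activates the alcohol carbon instead of the acyl carbon, so the O–CH2 bond is the one formed. Compound 5 is saponified (LiOH, THF/MeOH/H2O, 60 °C, then HCl) to pentacosanoic acid F3.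
   - Mitsunobu esterification of F3 with 6 (PPh3, DIAD, THF, 0 °C to rt) should give 7 without phenol protection. Only the aliphatic OH forms the alkoxyphosphonium ion, and the carboxylic acid is far more acidic than the phenol, so it is the pronucleophile that attacks.

**Further compounds**
F1 | step 1 | 2-(4-hydroxyphenyl)ethyl undec-10-enoate | C=CCCCCCCCCC(=O)OCCc1ccc(O)cc1
F2 | step 1 | 2-(4-hydroxyphenyl)ethyl pentacos-10-enoate (E/Z mixture expected, E isomer drawn) | CCCCCCCCCCCCCC/C=C/CCCCCCCCC(=O)OCCc1ccc(O)cc1
F3 | step 2 | pentacosanoic acid | CCCCCCCCCCCCCCCCCCCCCCCCC(=O)O
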